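The synthesis rests on cutting C12–C21 and O13–C14 (atoms numbered along the target SMILES). The key step exploits the acyloin pair formed by ketone C21 and oxygen-bearing C12 in the seven-membered ring, together with the 1,3 relation between O13 and carboxyl C14 on C16: a carbene catalyst joins the C21 aldehyde to the C12 aldehyde, and the new C12 alkoxide closes the γ-lactone ring, so both rings and the C12 centre arise in one operation. The precursor is a dibromo(ethyl)tetralin that carries a C11 formyl group, a C16 methyl ester and a C17 3-oxopropyl arm on one face; it is built from a cis-fused lactone that relays one catalytically set stereocentre.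

Key step: step 12

Remark: the ester α-centre C16 is not expected to epimerise under carbene conditions, so it is set cis to the C17 arm before the key step and only C11 and C12 are left to equilibrate; labels C11–C23 below follow the target SMILES, and compounds 18 and 20 carry the target configurations at C11, C16 and C17.

Step 1
Reactants: 1 (3-ethylphenyl)boronic acid; 2 furan-2(5H)-one
Product: 3 (4S)-4-(3-ethylphenyl)oxolan-2-one
Conditions: Rh(acac)(C2H4)2 (3 mol %), (S)-BINAP (3.3 mol %), dioxane/H2O 10:1, 100 °C
Reagents that add atoms: none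
Why: Rhodium-catalysed asymmetric 1,4-addition of an arylboronic acid to a butenolide (Hayashi–Miyaura reaction) is established chemistry, and the BINAP-bound aryl–rhodium species should add to one face of the enoate to set the benzylic centre (the later C11) with the (S) configuration, the ligand antipode being used should the sense of induction turn out opposite.

Step 2
Reactants: 3 (4S)-4-(3-ethylphenyl)oxolan-2-one; 4 tert-butyl bromoacetate
Product: 5 tert-butyl 2-[(3R,4S)-4-(3-ethylphenyl)-2-oxooxolan-3-yl]acetate (3,4-trans)
Conditions: LiN(SiMe3)2, THF, −78 °C; then 4, −78 → −40 °C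
Reagents that add atoms: none
Why: Alkylation of the lactone lithium enolate with an α-halo ester proceeds anti to the β-aryl group, so the acetic ester arm (the later C17 and C23) is placed trans to the aryl ring at the new centre (the later C16).

Step 3
Reactants: 5 tert-butyl 2-[(3R,4S)-4-(3-ethylphenyl)-2-oxooxolan-3-yl]acetate
Product: 7 (3aR,9bS)-8-ethyl-1,3a,4,9b-tetrahydronaphtho[1,2-c]furan-3,5-dione (trans-fused), via lactone acid 6 (not isolated)
Conditions: CF3CO2H, CH2Cl2, rt; evaporate; then P2O5 in MeSO3H (1:10 w/w), 40 °C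
Reagents that add atoms: none
Why: Acidolysis of the tert-butyl ester followed by intramolecular Friedel–Crafts acylation closes the six-membered ketone ring at the arene position para to the ethyl group and ortho to the lactone-bearing carbon, the activated and unhindered site, without touching either stereocentre.

Step 4
Reactants: 7 (3aR,9bS)-8-ethyl-1,3a,4,9b-tetrahydronaphtho[1,2-c]furan-3,5-dione
Product: 8 (3aS,9bS)-8-ethyl-1,3a,4,9b-tetrahydronaphtho[1,2-c]furan-3,5-dione (cis-fused)
Conditions: DBU (0.2 equiv), CH2Cl2, rt
Reagents that add atoms: none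
Why: Base-mediated epimerisation at the lactone α-carbon under thermodynamic control should favour the cis-fused γ-lactone, because a trans ring fusion on the flattened tetralone ring is strained, as is known for trans-fused aryltetralin lactones, while the non-acidic benzylic centre keeps its configuration.

Step 5
Reactants: 8 (3aS,9bS)-8-ethyl-1,3a,4,9b-tetrahydronaphtho[1,2-c]furan-3,5-dione
Product: 9 (3aS,9bS)-7,9-dibromo-8-ethyl-1,3a,4,9b-tetrahydronaphtho[1,2-c]furan-3,5-dione
Conditions: AlCl3 (4 equiv), Br2 (2.2 equiv), ClCH2CH2Cl, 0 → 40 °C, dark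
Reagents that add atoms: bromine, BrBr
Why: Electrophilic aromatic bromination under swamping-catalyst conditions: the AlCl3-bound ketone does not enolise and directs meta, and the ethyl group and the ring alkyl carbon direct ortho and para to the same two carbons, so both bromines should enter beside the ethyl group.

Step 6
Reactants: 9 (3aS,9bS)-7,9-dibromo-8-ethyl-1,3a,4,9b-tetrahydronaphtho[1,2-c]furan-3,5-dione; 10 3-bromoprop-1-ene (allyl bromide)
Product: 11 (3aR,4S,9bS)-4-allyl-7,9-dibromo-8-ethyl-1,3a,4,9b-tetrahydronaphtho[1,2-c]furan-3,5-dione (allyl trans to the lactone ring)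
Conditions: LiN(SiMe3)2 (1.05 equiv), THF, −78 °C; then 10, −78 → −20 °C
Reagents that add atoms: none
Why: Ketone enolate alkylation: the amide base removes a proton from the α-methylene of the aryl ketone (C17), the most acidic and least hindered site, and allyl bromide attacks the convex face of the cis-fused bicycle, anti to the lactone ring, although this centre is planarised again in step 7.

Step 7
Reactants: 11 (3aR,4S,9bS)-4-allyl-7,9-dibromo-8-ethyl-1,3a,4,9b-tetrahydronaphtho[1,2-c]furan-3,5-dione
Product: 12 (3aR,4R,9bS)-4-allyl-7,9-dibromo-8-ethyl-4-methyl-1,3a,4,9b-tetrahydronaphtho[1,2-c]furan-3,5-dione (allyl cis to the lactone ring)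
Conditions: KN(SiMe3)2 (1.1 equiv), THF, −78 → −40 °C; then MeI, −78 → 0 °C
Reagents that add atoms: iodomethane, CI
Why: Second ketone enolate alkylation forming the quaternary centre C17: the concave face is shielded by the lactone carbonyl carbon on C16 and by the C12 methylene, so methyl iodide should enter from the convex face and leave the allyl group on the lactone face, cis to C14 and C12.

Step 8
Reactants: 12 (3aR,4R,9bS)-4-allyl-7,9-dibromo-8-ethyl-4-methyl-1,3a,4,9b-tetrahydronaphtho[1,2-c]furan-3,5-dione
Product: 13 (3aR,4R,9bS)-4-allyl-7,9-dibromo-8-ethyl-4,5,5-trimethyl-3a,4,5,9b-tetrahydronaphtho[1,2-c]furan-3(1H)-one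
Conditions: Me2TiCl2 (from Me2Zn and TiCl4, 3 equiv), CH2Cl2, −30 °C → rt
Reagents that add atoms: dimethyltitanium dichloride, C[Ti](C)(Cl)Cl (prepared in the flask from dimethylzinc, C[Zn]C, and TiCl4)
Why: Reetz geminal dimethylation: methyl addition to the non-enolisable ketone gives a titanium alkoxide that ionises to a tertiary benzylic cation and takes up a second methyl group, a process known next to quaternary carbons, and lactones, aryl bromides and isolated alkenes are tolerated.

Step 9
Reactants: 13 (3aR,4R,9bS)-4-allyl-7,9-dibromo-8-ethyl-4,5,5-trimethyl-3a,4,5,9b-tetrahydronaphtho[1,2-c]furan-3(1H)-one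
Product: 15 (3aR,4R,9bS)-7,9-dibromo-8-ethyl-4-(3-hydroxypropyl)-4,5,5-trimethyl-3a,4,5,9b-tetrahydronaphtho[1,2-c]furan-3(1H)-one, via alkylborane 14 (not isolated)
Conditions: 9-BBN, THF, 0 °C → rt; then 30% H2O2, aq. NaOAc, 0 °C → rt
Reagents that add atoms: 9-borabicyclo[3.3.1]nonane, B1C2CCCC1CCC2 (its atoms stay only in 14); hydrogen peroxide, OO
Why: Brown hydroboration–oxidation: 9-BBN adds boron to the terminal carbon of the allyl group and buffered peroxide converts the borane to the primary alcohol (C21) without opening the lactone or touching the aryl bromides.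

Step 10
Reactants: 15 (3aR,4R,9bS)-7,9-dibromo-8-ethyl-4-(3-hydroxypropyl)-4,5,5-trimethyl-3a,4,5,9b-tetrahydronaphtho[1,2-c]furan-3(1H)-one
Product: 17 methyl (1S,2R,3R)-6,8-dibromo-7-ethyl-1-(hydroxymethyl)-3-(3-hydroxypropyl)-3,4,4-trimethyl-1,2,3,4-tetrahydronaphthalene-2-carboxylate, via potassium carboxylate 16 (not isolated)
Conditions: KOH (1.05 equiv), MeOH/H2O, 40 °C; evaporate to dryness; then MeI, DMF, 0 °C → rt; used at once
Reagents that add atoms: potassium hydroxide, [K+].[OH-]; iodomethane, CI
Why: Lactone saponification followed by O-alkylation of the carboxylate salt with methyl iodide gives the γ-hydroxy methyl ester without an acidic stage, which would close the lactone again, and leaves the three stereocentres untouched.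

Step 11
Reactants: 17 methyl (1S,2R,3R)-6,8-dibromo-7-ethyl-1-(hydroxymethyl)-3-(3-hydroxypropyl)-3,4,4-trimethyl-1,2,3,4-tetrahydronaphthalene-2-carboxylate
Product: 18 methyl (1S,2R,3R)-6,8-dibromo-7-ethyl-1-formyl-3,4,4-trimethyl-3-(3-oxopropyl)-1,2,3,4-tetrahydronaphthalene-2-carboxylate (formyl, ester and oxopropyl groups all cis)
Conditions: Dess–Martin periodinane (DMP, 2.6 equiv), NaHCO3, CH2Cl2, 0 °C → rt; used directly
Reagents that add atoms: none
Why: Dess–Martin oxidation converts both primary alcohols to aldehydes under mild buffered conditions, fast enough to consume the C12 carbinol before it can re-lactonise, and does not epimerise the ester-bearing centre.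

Step 12
Reactants: 18 methyl (1S,2R,3R)-6,8-dibromo-7-ethyl-1-formyl-3,4,4-trimethyl-3-(3-oxopropyl)-1,2,3,4-tetrahydronaphthalene-2-carboxylate
Product: 20 19,20-dihydrosalimabromide, via acyloin 19 (not isolated)
Conditions: 2-(pentafluorophenyl)-6,7-dihydro-5H-pyrrolo[2,1-c][1,2,4]triazol-2-ium tetrafluoroborate (20 mol %), DBU (20 mol %), THF (0.02 M), 40 °C
Reagents that add atoms: none
Why: Proposed new method: the triazolylidene adds to the less hindered aldehyde, C21 of the oxopropyl arm, and the resulting Breslow intermediate attacks the C12 formyl carbon across the ring (7-exo-trig, bond C12–C21); release of the carbene gives acyloin 19, whose C12 alkoxide then acylates on the neighbouring methyl ester (5-exo-trig, bond O13–C14) and expels methoxide. The closest known reaction type is the carbene-catalysed intramolecular crossed acyloin (benzoin) cyclisation of dialdehydes and keto aldehydes, which is established for five- and six-membered α-hydroxy ketones; the seven-membered closure locked by lactonisation is the unproven part. C12 is the new stereocentre and is set by the trap: acyloin formation is reversible, and only the epimer whose oxygen points toward the C16 ester can form the γ-lactone, which removes it from the equilibrium. C11 is an enolisable α-aryl aldehyde centre, so any epimer formed under the base returns through the enol to the cis isomer that cyclises, whereas C16 and C17 are fixed in 18 and hold the formyl group and the oxopropyl arm on the same face of the tetralin. The step needs the carbene to select C21 over C12, which the α-branching and the flanking aryl bromine at C12 should secure, and it needs the acyloin to outrun aldol reactions of the two aldehydes, which the catalytic base charge and the fast lactone trap should favour.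

Step 13
Reactants: 20 19,20-dihydrosalimabromide
Product: 21 salimabromide
Conditions: 2-iodoxybenzoic acid (IBX, 3 equiv), 4-methoxypyridine N-oxide (3 equiv), DMSO, rt
Reagents that add atoms: none
Why: IBX-mediated dehydrogenation of a ketone to an enone: the only α-carbon that can carry the new double bond is C20, because the other one, C12, is a bridgehead of the lactone bicycle, and C17 is quaternary, so a single ring-constrained C19=C20 double bond should form and no stereocentre is affected.

Compound list
1 | (3-ethylphenyl)boronic acid | CCc1cccc(c1)B(O)O | starting material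
2 | furan-2(5H)-one | O=C1OCC=C1 | starting material
3 | (4S)-4-(3-ethylphenyl)oxolan-2-one | CCc1cccc(c1)[C@H]1COC(=O)C1 | intermediate
4 | tert-butyl bromoacetate | CC(C)(C)OC(=O)CBr | starting material
5 | tert-butyl 2-[(3R,4S)-4-(3-ethylphenyl)-2-oxooxolan-3-yl]acetate (trans) | CCc1cccc(c1)[C@H]1COC(=O)[C@@H]1CC(=O)OC(C)(C)C | intermediate
6 | 2-[(3R,4S)-4-(3-ethylphenyl)-2-oxooxolan-3-yl]acetic acid | CCc1cccc(c1)[C@H]1COC(=O)[C@@H]1CC(=O)O | intermediate
7 | (3aR,9bS)-8-ethyl-1,3a,4,9b-tetrahydronaphtho[1,2-c]furan-3,5-dione (trans-fused) | CCc1ccc2c(c1)[C@H]1COC(=O)[C@@H]1CC2=O | intermediate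
8 | (3aS,9bS)-8-ethyl-1,3a,4,9b-tetrahydronaphtho[1,2-c]furan-3,5-dione (cis-fused) | CCc1ccc2c(c1)[C@H]1COC(=O)[C@H]1CC2=O | intermediate
9 | (3aS,9bS)-7,9-dibromo-8-ethyl-1,3a,4,9b-tetrahydronaphtho[1,2-c]furan-3,5-dione | CCc1c(Br)cc2c(c1Br)[C@H]1COC(=O)[C@H]1CC2=O | intermediate
10 | 3-bromoprop-1-ene (allyl bromide) | C=CCBr | starting material
11 | (3aR,4S,9bS)-4-allyl-7,9-dibromo-8-ethyl-1,3a,4,9b-tetrahydronaphtho[1,2-c]furan-3,5-dione | CCc1c(Br)cc2c(c1Br)[C@H]1COC(=O)[C@H]1[C@H](CC=C)C2=O | intermediate
12 | (3aR,4R,9bS)-4-allyl-7,9-dibromo-8-ethyl-4-methyl-1,3a,4,9b-tetrahydronaphtho[1,2-c]furan-3,5-dione | CCc1c(Br)cc2c(c1Br)[C@H]1COC(=O)[C@H]1[C@@](C)(CC=C)C2=O | intermediate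
13 | (3aR,4R,9bS)-4-allyl-7,9-dibromo-8-ethyl-4,5,5-trimethyl-3a,4,5,9b-tetrahydronaphtho[1,2-c]furan-3(1H)-one | CCc1c(Br)cc2c(c1Br)[C@H]1COC(=O)[C@H]1[C@@](C)(CC=C)C2(C)C | intermediate
14 | 9-[3-((3aR,4R,9bS)-7,9-dibromo-8-ethyl-4,5,5-trimethyl-3-oxo-1,3,3a,4,5,9b-hexahydronaphtho[1,2-c]furan-4-yl)propyl]-9-borabicyclo[3.3.1]nonane | CCc1c(Br)cc2c(c1Br)[C@H]1COC(=O)[C@H]1[C@@](C)(CCCB1C3CCCC1CCC3)C2(C)C | intermediate
15 | (3aR,4R,9bS)-7,9-dibromo-8-ethyl-4-(3-hydroxypropyl)-4,5,5-trimethyl-3a,4,5,9b-tetrahydronaphtho[1,2-c]furan-3(1H)-one | CCc1c(Br)cc2c(c1Br)[C@H]1COC(=O)[C@H]1[C@@](C)(CCCO)C2(C)C | intermediate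
16 | potassium (1S,2R,3R)-6,8-dibromo-7-ethyl-1-(hydroxymethyl)-3-(3-hydroxypropyl)-3,4,4-trimethyl-1,2,3,4-tetrahydronaphthalene-2-carboxylate | CCc1c(Br)cc2c(c1Br)[C@@H](CO)[C@@H](C(=O)[O-])[C@@](C)(CCCO)C2(C)C.[K+] | intermediate
17 | methyl (1S,2R,3R)-6,8-dibromo-7-ethyl-1-(hydroxymethyl)-3-(3-hydroxypropyl)-3,4,4-trimethyl-1,2,3,4-tetrahydronaphthalene-2-carboxylate | CCc1c(Br)cc2c(c1Br)[C@@H](CO)[C@@H](C(=O)OC)[C@@](C)(CCCO)C2(C)C | intermediate
18 | methyl (1S,2R,3R)-6,8-dibromo-7-ethyl-1-formyl-3,4,4-trimethyl-3-(3-oxopropyl)-1,2,3,4-tetrahydronaphthalene-2-carboxylate | CCc1c(Br)cc2c(c1Br)[C@@H](C=O)[C@@H](C(=O)OC)[C@@](C)(CCC=O)C2(C)C | intermediate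
19 | acyloin: seven-membered α-hydroxy ketone (hydroxyl on C12, ketone C21, ring C11–C12–C21–C20–C19–C17–C16) with the C16 methyl ester still open | CCc1c(Br)cc2c(c1Br)[C@H]1[C@H](O)C(=O)CC[C@](C)([C@@H]1C(=O)OC)C2(C)C | intermediate
20 | 19,20-dihydrosalimabromide (cycloheptanone bridging C11 and C17; γ-lactone O13–C14 across C11–C16) | CCc1c(Br)cc2c(c1Br)[C@H]1[C@@H]3OC(=O)[C@H]1[C@@](C)(CCC3=O)C2(C)C | intermediate
21 | salimabromide | CCc1c(Br)cc2c(c1Br)[C@H]1[C@@H]3OC(=O)[C@H]1[C@@](C)(C=CC3=O)C2(C)C | target

Total step count: 13. Longest linear sequence: 13 steps (from 1 and 2 to 21).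

Steps most likely to fail

Step 12 (proposed new method). The seven-membered closure may not compete: the Breslow intermediate may simply be reprotonated, or base-mediated intramolecular aldol reactions of the two aldehydes may consume the substrate. The fallback makes the same two bonds by known reductive chemistry. It sets out from 18: SmI2 in THF with t-BuOH (−78 °C → rt) couples the two aldehydes in a pinacol-type cyclisation, and the C12 alkoxide lactonises on the methyl ester (if necessary after brief treatment with DBU) to give the C21 carbinol lactone F1. Dess–Martin oxidation of the remaining secondary alcohol then gives 20, where the route is rejoined. Only the diol epimer whose C12 oxygen faces the ester can lactonise, so the C12 selectivity of the pinacol step would have to be checked.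

Step 8. Methyl transfer to the hindered carbonyl flanked by the quaternary C17 may be incomplete, or the benzylic cation may lose a proton to give an exocyclic alkene. The fallback separates the two bond formations and sets out from 12: MeMgBr with CeCl3 in THF (−78 → 0 °C) adds once to the ketone, chemoselectively over the lactone, to give the tertiary benzylic alcohol F2. Me3Al in CH2Cl2 (0 °C → rt) then ionises the isolated carbinol and delivers the second methyl group, returning to 13.

Step 10. The γ-hydroxy methyl ester may close back to the lactone during esterification or handling. The fallback never exposes a free γ-hydroxy ester and sets out from 15: after the same KOH opening to salt 16, TESCl and imidazole in DMF silylate both alkoxides and the carboxylate to give the tris(triethylsilyl) compound F3. Aqueous work-up cleaves only the silyl ester and gives the bis(silyl ether) acid F4, and TMSCHN2 in MeOH/toluene gives the bis(silyl ether) methyl ester F5. Swern oxidation ((COCl)2, DMSO, CH2Cl2, −78 °C; Et3N, → −20 °C), which oxidises primary triethylsilyl ethers directly to aldehydes, then gives 18, where the route is rejoined.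

Further compounds
F1 | step 12 | 19,20-dihydrosalimabromide with the C21 ketone as a secondary alcohol (configuration at C21 not defined) | CCc1c(Br)cc2c(c1Br)[C@H]1[C@@H]3OC(=O)[C@H]1[C@@](C)(CCC3O)C2(C)C
F2 | step 8 | (3aR,4R,9bS)-4-allyl-7,9-dibromo-8-ethyl-5-hydroxy-4,5-dimethyl-3a,4,5,9b-tetrahydronaphtho[1,2-c]furan-3(1H)-one (configuration at C5 not defined) | CCc1c(Br)cc2c(c1Br)[C@H]1COC(=O)[C@H]1[C@@](C)(CC=C)C2(C)O
F3 | step 10 | triethylsilyl (1S,2R,3R)-6,8-dibromo-7-ethyl-3,4,4-trimethyl-1-[(triethylsilyloxy)methyl]-3-[3-(triethylsilyloxy)propyl]-1,2,3,4-tetrahydronaphthalene-2-carboxylate | CCc1c(Br)cc2c(c1Br)[C@@H](CO[Si](CC)(CC)CC)[C@@H](C(=O)O[Si](CC)(CC)CC)[C@@](C)(CCCO[Si](CC)(CC)CC)C2(C)C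
F4 | step 10 | (1S,2R,3R)-6,8-dibromo-7-ethyl-3,4,4-trimethyl-1-[(triethylsilyloxy)methyl]-3-[3-(triethylsilyloxy)propyl]-1,2,3,4-tetrahydronaphthalene-2-carboxylic acid | CCc1c(Br)cc2c(c1Br)[C@@H](CO[Si](CC)(CC)CC)[C@@H](C(=O)O)[C@@](C)(CCCO[Si](CC)(CC)CC)C2(C)C
F5 | step 10 | methyl (1S,2R,3R)-6,8-dibromo-7-ethyl-3,4,4-trimethyl-1-[(triethylsilyloxy)methyl]-3-[3-(triethylsilyloxy)propyl]-1,2,3,4-tetrahydronaphthalene-2-carboxylate | CCc1c(Br)cc2c(c1Br)[C@@H](CO[Si](CC)(CC)CC)[C@@H](C(=O)OC)[C@@](C)(CCCO[Si](CC)(CC)CC)C2(C)C
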